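**Plan**
Locants (hydroazulene core): five-membered ring C1(Me2)–C2(=O)–C3H=C3a–C8a(OH); seven-membered ring C3a–C4(Me)–C5–C6(hemiketal)–C7(OH)–C8(=O)–C8a.
Outer cuts: C7–OH goes back to a ketone; the hemiketal O–C6 bond and the C5–CH2 bond are cut to the pyrone, one CH2 unit and the C5-enol of a 6,7,8-trione; the C6 oxygen is then removed.
Central cut: C8a(OH)–C8(=O) is a tertiary α-ketol whose acyl carbon C8 lies in the seven-membered ring. Returning the alkene carbon C3a from C8a to C8 gives an 8a-hydroxy-decalin-1,3,8-trione, so the five-membered ring comes from a six-membered ring by contraction while the seven-membered ring grows from a cyclohexanone.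
The decalin (naphthalene locants) is cut at C1–C8a (vinylogous Dieckmann) and C4–C4a (Michael addition, sulfoxide elimination) into (R)-4-methylcyclohex-2-enone and a C5 β-keto sulfoxide ester.
Forward order: cyclohexenone ring B, annulation of ring A, 8a-hydroxylation, 6/6 to 5/7 shift, C6 oxidation, pyrone annulation (dihydropyran ring), C7 reduction.
Stereochemistry: C4 by enantioselective deprotonation; decalin 8a-OH anti to the methyl, then handed on suprafacially to C8a of the hydroazulene in a Mg chelate; C5/C6 thermodynamic; C7 by OH-directed hydride delivery.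

Key step: step 7

Remark: C5 and C6 of the target can epimerise through the open 6-keto/enol form; the target configuration there (dihydropyran trans-fused, anomeric OH axial, C5–CH2 trans to the C4 methyl) is assumed to be the thermodynamically preferred one.

**Step 1**
Reactants: 1 4-methylcyclohexanone
Product: 2 (R)-trimethyl[(4-methylcyclohex-1-en-1-yl)oxy]silane
Conditions: (S,S)-bis(1-phenylethyl)amine, n-BuLi, THF, −78 °C; then 1 and TMSCl (internal quench), −100 → −78 °C
Reagents that add atoms: chlorotrimethylsilane, C[Si](C)(C)Cl
Why: Enantioselective deprotonation of the prochiral ketone by a C2-symmetric chiral lithium amide with internal silyl quench (Simpkins–Koga desymmetrisation) removes one of the two enantiotopic axial α-hydrogens and so fixes the methyl-bearing carbon as R (sense taken by analogy with 4-tert-butylcyclohexanone; the antipodal amine is used if the sense is reversed).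

**Step 2**
Reactants: 2 (R)-trimethyl[(4-methylcyclohex-1-en-1-yl)oxy]silane
Product: 3 (R)-4-methylcyclohex-2-en-1-one
Conditions: Pd(OAc)2 (10 mol %), O2 (1 atm), DMSO, 23 °C
Reagents that add atoms: none
Why: Saegusa–Ito oxidation: the Pd(II) enolate formed from the enol silane undergoes β-hydride elimination only on the side of the former enol double bond, which should give the 2-enone with the γ-stereocentre untouched.

**Step 3**
Reactants: 4 dimethyl 2,2-dimethylmalonate; 5 methyl phenyl sulfoxide
Product: 6 methyl 2,2-dimethyl-3-oxo-4-(phenylsulfinyl)butanoate (racemic at sulfur)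
Conditions: 5 (2.1 equiv), LDA (2.1 equiv), THF, −78 °C; then 4, −78 → 0 °C; aq. NH4Cl
Reagents that add atoms: none
Why: Claisen-type acylation of the α-sulfinyl carbanion by one ester group (Corey–Chaykovsky β-keto sulfoxide synthesis); the product is deprotonated at once by the second equivalent of carbanion, which protects it and the remaining hindered ester from further attack.

**Step 4**
Reactants: 3 (R)-4-methylcyclohex-2-en-1-one; 6 methyl 2,2-dimethyl-3-oxo-4-(phenylsulfinyl)butanoate
Product: 8 methyl (R)-2,2-dimethyl-4-(6-methyl-3-oxocyclohex-1-en-1-yl)-3-oxobutanoate, via Michael adduct 7 (not isolated)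
Conditions: DBU (0.3 equiv), THF, 23 °C; then toluene, CaCO3, 80 °C
Reagents that add atoms: none
Why: Base-catalysed Michael addition of the β-keto sulfoxide to the enone β-carbon, then thermal syn-elimination of benzenesulfenic acid (sulfoxide pyrolysis) in which the ring CH is the only β-hydrogen, so the enone level of ring A is reached without an oxidant and the irreversible elimination pulls the reversible Michael step; the new centres of 7 are destroyed again and 8 (drawn as the ring-conjugated tautomer) keeps only the methyl stereocentre.

**Step 5**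
Reactants: 8 methyl (R)-2,2-dimethyl-4-(6-methyl-3-oxocyclohex-1-en-1-yl)-3-oxobutanoate
Product: 9 (5R)-8-hydroxy-2,2,5-trimethyl-6,7-dihydronaphthalene-1,3(2H,5H)-dione (enol form of the 1,3,8-trione)
Conditions: KOt-Bu (2.2 equiv), THF, 0 → 23 °C; then 1 M HCl
Reagents that add atoms: none
Why: Vinylogous Dieckmann (intramolecular Claisen) condensation: the doubly stabilised anion of 8 attacks the neopentyl ester through the ring carbon α to the ring ketone in a 6-exo-trig closure (attack through the side-chain carbon would give a four-membered ring), and the β-triketone product is removed from all equilibria as its enolate.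

**Step 6**
Reactants: 9 (5R)-8-hydroxy-2,2,5-trimethyl-6,7-dihydronaphthalene-1,3(2H,5H)-dione
Product: 10 (5R,8aS)-8a-hydroxy-2,2,5-trimethyl-5,6,7,8a-tetrahydronaphthalene-1,3,8(2H)-trione
Conditions: dimethyldioxirane (1.1 equiv), acetone, −40 → 0 °C
Reagents that add atoms: dimethyldioxirane, CC1(C)OO1
Why: Electrophilic hydroxylation of a β-dicarbonyl enol by a dioxirane (enol epoxidation and opening, Rubottom-type) at the ring-fusion carbon C8a, the only enol carbon; allylic 1,3-strain with C4–H holds the C5 methyl pseudoaxial, so oxygen should be delivered to the opposite face and the new tertiary OH stands trans to that methyl (8aS).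

**Step 7**
Reactants: 10 (5R,8aS)-8a-hydroxy-2,2,5-trimethyl-5,6,7,8a-tetrahydronaphthalene-1,3,8(2H)-trione
Product: 11 (4R,8aR)-7,8a-dihydroxy-1,1,4-trimethyl-4,5-dihydroazulene-2,8(1H,8aH)-dione (diosphenol form of the 2,7,8-trione)
Conditions: Mg(OTf)2 (1.2 equiv), Et3N (2.5 equiv), MeCN, 40 °C; then aq. NaH2PO4
Reagents that add atoms: none
Why: Mg(II)/Et3N turn the tertiary 8a-OH into a magnesium alkoxide chelated to the C1 ketone, and the ring-fusion bond C8a–C4a (alkenyl carbon) then shifts suprafacially from C8a to C1 through a three-centre transition state while C8a becomes a ketone, so the cyclohexene-1,3-dione ring (C1, C2, C3, C4, C4a, C8a) loses C8a and becomes the cyclopentenone and the cyclohexanone ring gains C1 and becomes the seven-membered 7,8-dione. The closest known reaction type is the α-ketol (acyloin) ring contraction of cyclic 2-hydroxy-1,3-diones, as in the Mg-promoted isomerisation of hop α-acids to iso-α-acids. No ring is closed by a cyclisation: both new rings come from the one 1,2-shift (6→5 contraction and 6→7 expansion across the shared bond). The only new stereocentre, the cyclopentenone carbinol (old C1, new C8a), is set by chirality transfer from the old C8a: in the syn-periplanar O–C8a–C1=O chelate C4a reaches only the carbonyl face on which the old OH stands, so the new OH takes the face of the old one, anti to the methyl (8aR), and the old centre is spent. The step needs migration of C4a to C1 and not of C4a to C8 or of an acyl carbon: acyl shifts would give bridged bicycles with a bridgehead alkene, and the shift to C8 leaves a non-enolisable vicinal dione that reverts, whereas the wanted product is drained as the magnesium diosphenolate of its enolisable 7,8-dione. This exchange of a blocked trione with parallel peri carbonyls (C1, C8) for a chelated enolate is the expected driving force.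

**Step 8**
Reactants: 11 (4R,8aR)-7,8a-dihydroxy-1,1,4-trimethyl-4,5-dihydroazulene-2,8(1H,8aH)-dione
Product: 13 (4R,8aR)-6,8a-dihydroxy-1,1,4-trimethyl-1,4-dihydroazulene-2,7,8(8aH)-trione, via ene-diol 12 (not isolated)
Conditions: dimethyldioxirane (1.05 equiv), acetone, −40 °C; evaporate; Dess–Martin periodinane (1.3 equiv), NaHCO3, CH2Cl2, 0 °C
Reagents that add atoms: dimethyldioxirane, CC1(C)OO1
Why: Rubottom-type hydroxylation of the electron-rich diosphenol double bond at C6, then Dess–Martin oxidation of the resulting ene-diol/α-ketol to the 6,7,8-trione, which can enolise only toward C5 (C8a is quaternary) and should rest as the kojic-acid-like 6-hydroxy-5-ene; no stereocentre is formed.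

**Step 9**
Reactants: 13 (4R,8aR)-6,8a-dihydroxy-1,1,4-trimethyl-1,4-dihydroazulene-2,7,8(8aH)-trione; 14 4-hydroxy-5,6-dimethyl-2H-pyran-2-one
Product: 17 7-oxo hemiketal (the target with C7 as ketone; 4R,5R,6S,8aR), via Mannich base 15 (not isolated), via exo-methylene trione 16 (not isolated)
Conditions: Eschenmoser's salt (1.1 equiv), CH2Cl2, 23 °C; then 14 (1.3 equiv), MeCN, 50 °C; aq. NaHCO3
Reagents that add atoms: N,N-dimethylmethyleneiminium iodide, C=[N+](C)C.[I-]
Why: Mannich aminomethylation at the enol carbon C5 (as in kojic acid), E1cB loss of dimethylamine to the exo-methylene trione, conjugate addition of pyrone C3 (warfarin-type Michael addition) and closure of the pyrone 4-OH onto the C6 ketone as a six-membered hemiketal (6-exo-trig); C5 and C6 are epimerisable through the open form and should settle with CH2 trans to the C4 methyl and as the trans-fused dihydropyran with axial anomeric OH.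

**Step 10**
Reactants: 17 7-oxo hemiketal
Product: 18 CNP0525404.1 (4R,5R,6S,7R,8aR)
Conditions: Me4NBH(OAc)3 (1.5 equiv), MeCN/AcOH 1:1, −30 °C
Reagents that add atoms: none
Why: Hydroxyl-directed triacetoxyborohydride reduction (Evans–Saksena type): boron bound to the tertiary C8a–OH delivers hydride through a six-membered transition state to the C7 carbonyl, the more electrophilic and less hindered member of the 7,8-dione, on the face of that OH, so the new C7–OH should be anti to it (7R) while the cyclopentenone and the pyrone stay untouched.

**Compound list**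
1 | 4-methylcyclohexanone | CC1CCC(=O)CC1 | starting material
2 | (R)-trimethyl[(4-methylcyclohex-1-en-1-yl)oxy]silane | C[Si](C)(C)OC1=CC[C@H](C)CC1 | intermediate
3 | (R)-4-methylcyclohex-2-en-1-one | O=C1C=C[C@H](C)CC1 | intermediate
4 | dimethyl 2,2-dimethylmalonate | COC(=O)C(C)(C)C(=O)OC | starting material
5 | methyl phenyl sulfoxide (racemic) | CS(=O)c1ccccc1 | starting material
6 | methyl 2,2-dimethyl-3-oxo-4-(phenylsulfinyl)butanoate | COC(=O)C(C)(C)C(=O)CS(=O)c1ccccc1 | intermediate
7 | Michael adduct: methyl 2,2-dimethyl-4-[(2R)-2-methyl-5-oxocyclohexyl]-3-oxo-4-(phenylsulfinyl)butanoate (mixture at the other centres) | COC(=O)C(C)(C)C(=O)C(C1CC(=O)CC[C@H]1C)S(=O)c1ccccc1 | intermediate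
8 | methyl (R)-2,2-dimethyl-4-(6-methyl-3-oxocyclohex-1-en-1-yl)-3-oxobutanoate | COC(=O)C(C)(C)C(=O)CC1=CC(=O)CC[C@H]1C | intermediate
9 | (5R)-8-hydroxy-2,2,5-trimethyl-6,7-dihydronaphthalene-1,3(2H,5H)-dione | C[C@@H]1CCC(O)=C2C(=O)C(C)(C)C(=O)C=C12 | intermediate
10 | (5R,8aS)-8a-hydroxy-2,2,5-trimethyl-5,6,7,8a-tetrahydronaphthalene-1,3,8(2H)-trione | C[C@@H]1CCC(=O)[C@]2(O)C(=O)C(C)(C)C(=O)C=C12 | intermediate
11 | (4R,8aR)-7,8a-dihydroxy-1,1,4-trimethyl-4,5-dihydroazulene-2,8(1H,8aH)-dione | C[C@@H]1CC=C(O)C(=O)[C@@]2(O)C1=CC(=O)C2(C)C | intermediate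
12 | ene-diol: (4R,8aR)-6,7,8a-trihydroxy-1,1,4-trimethyl-4,5-dihydroazulene-2,8(1H,8aH)-dione | C[C@@H]1CC(O)=C(O)C(=O)[C@@]2(O)C1=CC(=O)C2(C)C | intermediate
13 | (4R,8aR)-6,8a-dihydroxy-1,1,4-trimethyl-1,4-dihydroazulene-2,7,8(8aH)-trione | C[C@@H]1C=C(O)C(=O)C(=O)[C@@]2(O)C1=CC(=O)C2(C)C | intermediate
14 | 4-hydroxy-5,6-dimethyl-2H-pyran-2-one | Cc1oc(=O)cc(O)c1C | starting material
15 | Mannich base: 13 carrying CH2NMe2 at C5 (configuration of 13 retained) | C[C@@H]1C(CN(C)C)=C(O)C(=O)C(=O)[C@@]2(O)C1=CC(=O)C2(C)C | intermediate
16 | exo-methylene trione: 5-methylene-6,7,8-trione of the same core (configuration of 13 retained) | C[C@@H]1C(=C)C(=O)C(=O)C(=O)[C@@]2(O)C1=CC(=O)C2(C)C | intermediate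
17 | 7-oxo hemiketal: 5,6-dimethyl-2-pyranone fused through O–C6 and CH2–C5 to the hydroazulene core, OH at C6 and C8a, C=O at C2, C7, C8 (4R,5R,6S,8aR) | Cc1oc(=O)c2c(c1C)O[C@]1(O)C(=O)C(=O)[C@@]3(O)C(=CC(=O)C3(C)C)[C@H](C)[C@H]1C2 | intermediate
18 | CNP0525404.1: as 17 with C7 as CH–OH (4R,5R,6S,7R,8aR) | Cc1oc(=O)c2c(c1C)O[C@]1(O)[C@H](O)C(=O)[C@@]3(O)C(=CC(=O)C3(C)C)[C@H](C)[C@H]1C2 | target

**Totals**
Total step count: 10. Longest linear sequence: 9 steps (1, 2, 4, 5, 6, 7, 8, 9, 10).

**Three steps most likely to fail**

Step 7. The acyloin equilibrium may rest on the side of the decalin ketol, material may leak into the isomer formed by migration to C8, or chelation may be incomplete so that the shift loses part of its facial fidelity. Fallback (kinetic capture of the product instead of equilibrium control): setting out from 10, the Mg-chelated shift is run with TBSCl present, so that the magnesium diosphenolate is O-silylated as it forms and gives the 7-silyl dienol ether F1. The hindered tertiary magnesium alkoxide of 10 should not be silylated, and F1 cannot take part in the back reaction, so 10 is drained through the small equilibrium share. HF·pyridine in THF then frees the diosphenol and the route is rejoined at 11.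

Step 9. The enol carbon of the electron-poor trione may be too weak a nucleophile for aminomethylation, the exo-methylene trione may oligomerise before the pyrone adds, and the doubly allylic C4–H may epimerise through an extended dienol. Fallback (roles reversed, cycloaddition instead of Mannich/Michael): setting out from 13, the acidic enol OH is silylated (TBSCl, imidazole) to the 6-silyloxy enol ether F2, which can no longer tautomerise. Separately 14 and Eschenmoser's salt give the pyrone Mannich base F3. Heating F2 with F3 in toluene at 100 °C makes F3 lose dimethylamine to the pyrone quinone methide F4, which adds across the silyl enol ether in an inverse-demand hetero-Diels–Alder reaction (Tietze type), anti to the C4 methyl, to the cis-fused silyl ketal F5. HF·pyridine frees the hemiketal, which equilibrates through its open form, and the route is rejoined at 17.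

Step 10. Hydride may be delivered to the C8 carbonyl or to the wrong face of C7, or the α-ketol formed may be reduced further. Fallback (temporary silicon tether instead of an external hydride): setting out from 17, the hemiketal OH is silylated with chlorodiisopropylsilane/imidazole to the hydridosilyl ether F6. Catalytic TBAF then triggers intramolecular hydrosilylation of the neighbouring C7 ketone only, from the face of the tether, giving the cyclic dioxasilolane F7. HF·pyridine removes the silylene and the route is rejoined at 18.

**Further compounds**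
F1 | step 7 | 7-O-TBS dienol ether of 11 | C[C@@H]1CC=C(O[Si](C)(C)C(C)(C)C)C(=O)[C@@]2(O)C1=CC(=O)C2(C)C
F2 | step 9 | 6-O-TBS enol ether of 13 | C[C@@H]1C=C(O[Si](C)(C)C(C)(C)C)C(=O)C(=O)[C@@]2(O)C1=CC(=O)C2(C)C
F3 | step 9 | 3-[(dimethylamino)methyl]-4-hydroxy-5,6-dimethyl-2H-pyran-2-one | Cc1oc(=O)c(CN(C)C)c(O)c1C
F4 | step 9 | 5,6-dimethyl-3-methylene-2H-pyran-2,4(3H)-dione (quinone methide) | CC1=C(C)C(=O)C(=C)C(=O)O1
F5 | step 9 | cis-fused 6-O-TBS ketal cycloadduct (6-epimeric silyl ketal of 17) | Cc1oc(=O)c2c(c1C)O[C@@]1(O[Si](C)(C)C(C)(C)C)C(=O)C(=O)[C@@]3(O)C(=CC(=O)C3(C)C)[C@H](C)[C@H]1C2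
F6 | step 10 | 6-O-(diisopropylsilyl) ether of 17 | Cc1oc(=O)c2c(c1C)O[C@]1(O[SiH](C(C)C)C(C)C)C(=O)C(=O)[C@@]3(O)C(=CC(=O)C3(C)C)[C@H](C)[C@H]1C2
F7 | step 10 | 6,7-O-diisopropylsilylene derivative of 18 | Cc1oc(=O)c2c(c1C)O[C@@]13O[Si](C(C)C)(C(C)C)O[C@@H]3C(=O)[C@@]4(O)C(=CC(=O)C4(C)C)[C@H](C)[C@H]1C2
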